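**Retrosynthetic overview**

- The target is a trans-2-aryl-3-hydroxymethyl-7-methoxy-2,3-dihydrobenzofuran with a 3-sulfooxypropyl chain at C5. The late disconnections are two O-benzyl groups, the side-chain O–SO3H bond, the C3 CH2OH (back to a methyl ester) and the trans relationship (back to the kinetic cis ester by C3 epimerisation).
- The plan rests on ring B (O1–C2–C3–C3a–C7a). Its C2–C3 bond joins C2, a benzylic carbon carrying O1 and ring C, to C3, which carries a one-carbon oxygenated arm. An ester-bearing carbene at C3 makes exactly this bond when it inserts into an ArO–CH2–Ar C–H bond, so C2–C3 is cut to an ortho-(benzyloxy)aryldiazoacetate.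
- The diazo ester comes from the arylacetate by diazo transfer. The arylacetate comes from an aryl iodide by palladium-catalysed coupling with the zinc enolate of methyl acetate. The aryl iodide comes from eugenol (hydroboration, ortho-iodination), and the ArO–CH2 bond from a Williamson alkylation with the benzyl chloride made from O-benzylvanillin.
- Ring order: rings A and C are bought (eugenol, O-benzylvanillin). Ring B is the only ring built, in the carbene insertion, which sets C2 and, provisionally, C3.

Key step: step 9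

Assumption 1: the (R)-configured phthalimido-tert-leucinate ligand is taken to deliver (2S) at C2; if a trial run shows the opposite sense, the mirror-image catalyst Rh2(S-PTTL)4 is used in the same step with nothing else changed.

Assumption 2: the target is drawn as the free hydrogen sulfate; it is taken to tolerate brief handling as the acid at 0 °C, the sodium salt 19 being the form to store.

Abbreviations: TBS = tert-butyldimethylsilyl; Bn = benzyl; 9-BBN = 9-borabicyclo[3.3.1]nonane; p-ABSA = 4-acetamidobenzenesulfonyl azide; DBU = 1,8-diazabicyclo[5.4.0]undec-7-ene; PTTL = N-phthaloyl-tert-leucinate; dba = dibenzylideneacetone; Q-Phos = 1,2,3,4,5-pentaphenyl-1'-(di-tert-butylphosphino)ferrocene.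

**Route**

Step 1
Reactants: 1 eugenol
Product: 3 dihydroconiferyl alcohol [3-(4-hydroxy-3-methoxyphenyl)propan-1-ol], via bis(9-BBN) adduct 2 (not isolated)
Conditions: 9-BBN (2.3 equiv), THF, 0 °C → rt; then aq. NaOH, H2O2, 0 °C → rt
Reagents that add atoms: hydrogen peroxide, OO (the hydroxyl oxygen of 3); 9-BBN, B1C2CCCC1CCC2 (boron of intermediate 2 only)
Why: Brown hydroboration–oxidation, in which the hindered dialkylborane places boron on the terminal alkene carbon (a second equivalent is taken up by the phenol O–H) and alkaline peroxide then converts the C–B bond into C–OH and frees the phenol.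

Step 2
Reactants: 3 dihydroconiferyl alcohol
Product: 4 3-(4-hydroxy-3-iodo-5-methoxyphenyl)propan-1-ol
Conditions: I2 (1.05 equiv), NaHCO3, THF/H2O, 0 °C → rt
Reagents that add atoms: iodine, [I][I]
Why: Electrophilic aromatic iodination through the phenoxide, where the para position is blocked by the propyl chain and one ortho position by OMe, so iodine should enter the only free position ortho to the hydroxyl.

Step 3
Reactants: 5 4-(benzyloxy)-3-methoxybenzaldehyde (O-benzylvanillin)
Product: 6 [4-(benzyloxy)-3-methoxyphenyl]methanol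
Conditions: NaBH4, MeOH, 0 °C
Reagents that add atoms: none
Why: Borohydride reduction of an aromatic aldehyde to the benzylic alcohol, to which the aryl benzyl ether is inert.

Step 4
Reactants: 6 [4-(benzyloxy)-3-methoxyphenyl]methanol
Product: 7 1-(benzyloxy)-4-(chloromethyl)-2-methoxybenzene
Conditions: SOCl2, CH2Cl2, 0 °C → rt; concentrated and used at once
Reagents that add atoms: thionyl chloride, O=S(Cl)Cl
Why: Chlorodehydroxylation through the chlorosulfite, which an electron-rich benzylic alcohol undergoes readily with loss of SO2.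

Step 5
Reactants: 4 3-(4-hydroxy-3-iodo-5-methoxyphenyl)propan-1-ol; 7 1-(benzyloxy)-4-(chloromethyl)-2-methoxybenzene
Product: 8 3-(4-{[4-(benzyloxy)-3-methoxyphenyl]methoxy}-3-iodo-5-methoxyphenyl)propan-1-ol
Conditions: K2CO3, KI (cat.), DMF, 40 °C
Reagents that add atoms: none
Why: Williamson ether synthesis in which carbonate deprotonates only the phenol (made more acidic by the ortho iodine), so the aliphatic hydroxyl should stay unalkylated.

Step 6
Reactants: 8 3-(4-{[4-(benzyloxy)-3-methoxyphenyl]methoxy}-3-iodo-5-methoxyphenyl)propan-1-ol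
Product: 9 TBS ether, tert-butyl[3-(4-{[4-(benzyloxy)-3-methoxyphenyl]methoxy}-3-iodo-5-methoxyphenyl)propoxy]dimethylsilane
Conditions: TBSCl, imidazole, CH2Cl2, rt
Reagents that add atoms: tert-butyldimethylsilyl chloride, CC(C)(C)[Si](C)(C)Cl
Why: Imidazole-promoted silylation of the only free hydroxyl, giving an ether that tolerates organozinc, carbene, methoxide and hydride conditions.

Step 7
Reactants: 9 aryl iodide TBS ether
Product: 10 methyl 2-[2-{[4-(benzyloxy)-3-methoxyphenyl]methoxy}-5-{3-[(tert-butyldimethylsilyl)oxy]propyl}-3-methoxyphenyl]acetate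
Conditions: BrZnCH2CO2Me (from BrCH2CO2Me, Zn dust, Me3SiCl cat., THF), Pd(dba)2 (5 mol %), Q-Phos (5 mol %), THF, rt → 50 °C
Reagents that add atoms: methyl bromoacetate, COC(=O)CBr (delivered as its zinc enolate)
Why: Negishi-type cross-coupling of a Reformatsky reagent (palladium-catalysed α-arylation of a zinc ester enolate), in which oxidative addition of zerovalent palladium to the aryl iodide, transmetalation and reductive elimination give the arylacetate under nearly neutral conditions that spare the silyl and benzyl ethers.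

Step 8
Reactants: 10 methyl arylacetate
Product: 11 methyl 2-diazo-2-[2-{[4-(benzyloxy)-3-methoxyphenyl]methoxy}-5-{3-[(tert-butyldimethylsilyl)oxy]propyl}-3-methoxyphenyl]acetate
Conditions: p-ABSA, DBU, MeCN, 0 °C → rt
Reagents that add atoms: 4-acetamidobenzenesulfonyl azide, CC(=O)Nc1ccc(cc1)S(=O)(=O)N=[N+]=[N-]
Why: Regitz diazo transfer, in which the DBU-generated arylacetate enolate attacks the terminal azide nitrogen and the adduct collapses to the aryldiazoacetate and the sulfonamide.

Step 9
Reactants: 11 aryldiazoacetate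
Product: 12 methyl (2S,3R)-2-[4-(benzyloxy)-3-methoxyphenyl]-5-{3-[(tert-butyldimethylsilyl)oxy]propyl}-7-methoxy-2,3-dihydro-1-benzofuran-3-carboxylate (cis)
Conditions: Rh2(R-PTTL)4 (dirhodium tetrakis[N-phthaloyl-(R)-tert-leucinate], 1 mol %), toluene, −78 °C → −60 °C, slow addition of 11
Reagents that add atoms: none
Why: Loss of N2 from 11 at the dirhodium core gives an electrophilic donor/acceptor rhodium carbene at the future C3, which takes up hydride from the ArO–CH2–Ar carbon five atoms away while the C2–C3 bond forms in the same three-centre, asynchronous transition state. The closest known reaction type is the dirhodium-carboxylate-catalysed enantioselective intramolecular C–H insertion of methyl 2-(benzyloxy)aryldiazoacetates into the benzylic ether C–H bond, which gives cis-2-aryl-2,3-dihydrobenzofuran-3-carboxylates. Ring B closes by 1,5-insertion, the new bond joining the carbene carbon to the fifth atom of the chain so that the five-membered O1–C2–C3–C3a–C7a ring results. C2 is set by the chiral wall of phthalimido-tert-leucinate ligands, which selects one of the two enantiotopic benzylic hydrogens; C3 is set cis to the aryl group by the compact transition state, a kinetic outcome that step 10 then corrects. The step needs site selectivity, which the substrate secures because only this C–H bond can give a five-membered ring and it is activated both by the ether oxygen and by the electron-rich aryl group; it also needs chemoselectivity over arene cyclopropanation and carbene dimerisation, which slow addition to the catalyst at low temperature should favour.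

Step 10
Reactants: 12 cis ester
Product: 13 methyl (2S,3S)-2-[4-(benzyloxy)-3-methoxyphenyl]-5-{3-[(tert-butyldimethylsilyl)oxy]propyl}-7-methoxy-2,3-dihydro-1-benzofuran-3-carboxylate (trans)
Conditions: NaOMe (0.3 equiv), MeOH/THF, 0 °C → rt
Reagents that add atoms: none
Why: Base-mediated epimerisation through the ester enolate under thermodynamic control, which should move the C3 ester to the less hindered face trans to the C2 aryl group while the non-enolisable C2 centre is untouched.

Step 11
Reactants: 13 trans ester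
Product: 14 [(2S,3R)-2-[4-(benzyloxy)-3-methoxyphenyl]-5-{3-[(tert-butyldimethylsilyl)oxy]propyl}-7-methoxy-2,3-dihydro-1-benzofuran-3-yl]methanol
Conditions: LiAlH4, THF, 0 °C
Reagents that add atoms: none
Why: Hydride reduction of the ester to the primary alcohol, fast enough at 0 °C that C3 is not disturbed (the descriptor changes from S to R only because the substituent priorities change).

Step 12
Reactants: 14 primary alcohol
Product: 15 tert-butyl{3-[(2S,3R)-2-[4-(benzyloxy)-3-methoxyphenyl]-3-[(benzyloxy)methyl]-7-methoxy-2,3-dihydro-1-benzofuran-5-yl]propoxy}dimethylsilane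
Conditions: NaH, BnBr, Bu4NI (cat.), THF, 0 °C → rt
Reagents that add atoms: benzyl bromide, BrCc1ccccc1
Why: Williamson benzylation of the only free hydroxyl, which marks the C3 hydroxymethyl group as the one that must not be sulfated and puts it under the same protecting group as the phenol.

Step 13
Reactants: 15 bis-benzyl TBS ether
Product: 16 3-[(2S,3R)-2-[4-(benzyloxy)-3-methoxyphenyl]-3-[(benzyloxy)methyl]-7-methoxy-2,3-dihydro-1-benzofuran-5-yl]propan-1-ol
Conditions: Bu4NF, THF, 0 °C → rt
Reagents that add atoms: none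
Why: Fluoride-driven desilylation (strong Si–F bond) that frees the side-chain primary alcohol and leaves both benzyl ethers in place.

Step 14
Reactants: 16 side-chain alcohol
Product: 18 sodium 3-[(2S,3R)-2-[4-(benzyloxy)-3-methoxyphenyl]-3-[(benzyloxy)methyl]-7-methoxy-2,3-dihydro-1-benzofuran-5-yl]propyl sulfate, via pyridinium sulfate 17 (not isolated)
Conditions: SO3·pyridine (3 equiv), pyridine, rt; then aq. NaHCO3; reversed-phase chromatography
Reagents that add atoms: sulfur trioxide–pyridine complex, [O-]S(=O)(=O)[n+]1ccccc1; sodium hydrogencarbonate, [Na+].OC([O-])=O (sodium counter-ion)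
Why: O-Sulfation of the single free alcohol by transfer of SO3 from its pyridine adduct, followed by exchange of pyridinium for sodium so that no amine is left to inhibit the palladium catalyst of the next step.

Step 15
Reactants: 18 sodium sulfate bis-benzyl ether
Product: 20 3-[(2S,3R)-2-(4-hydroxy-3-methoxyphenyl)-3-(hydroxymethyl)-7-methoxy-2,3-dihydro-1-benzofuran-5-yl]propyl hydrogen sulfate (target, CNP0220090.1), via sodium salt 19 (not isolated)
Conditions: H2 (1 atm), Pd/C (10 wt %), MeOH/EtOAc, rt; filter; aq. HCl (1.0 equiv), 0 °C; C18 desalting, freeze-drying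
Reagents that add atoms: none
Why: Heterogeneous palladium-catalysed hydrogenolysis should cleave the aryl benzyl and the primary alkyl benzyl ether while the hindered, cyclic C2–O1 bond reacts more slowly at 1 atm and rt, and one equivalent of HCl then protonates the sulfate without touching a stereocentre.

**Compound list**

1 | eugenol (4-allyl-2-methoxyphenol) | C=CCc1ccc(O)c(OC)c1 | starting material
2 | 9-{3-[4-(9-borabicyclo[3.3.1]nonan-9-yloxy)-3-methoxyphenyl]propyl}-9-borabicyclo[3.3.1]nonane | COc1cc(CCCB2C3CCCC2CCC3)ccc1OB1C2CCCC1CCC2 | intermediate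
3 | 3-(4-hydroxy-3-methoxyphenyl)propan-1-ol (dihydroconiferyl alcohol) | COc1cc(CCCO)ccc1O | intermediate
4 | 3-(4-hydroxy-3-iodo-5-methoxyphenyl)propan-1-ol | COc1cc(CCCO)cc(I)c1O | intermediate
5 | 4-(benzyloxy)-3-methoxybenzaldehyde (O-benzylvanillin) | COc1cc(C=O)ccc1OCc1ccccc1 | starting material
6 | [4-(benzyloxy)-3-methoxyphenyl]methanol | COc1cc(CO)ccc1OCc1ccccc1 | intermediate
7 | 1-(benzyloxy)-4-(chloromethyl)-2-methoxybenzene | COc1cc(CCl)ccc1OCc1ccccc1 | intermediate
8 | 3-(4-{[4-(benzyloxy)-3-methoxyphenyl]methoxy}-3-iodo-5-methoxyphenyl)propan-1-ol | COc1cc(CCCO)cc(I)c1OCc1ccc(OCc2ccccc2)c(OC)c1 | intermediate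
9 | tert-butyl[3-(4-{[4-(benzyloxy)-3-methoxyphenyl]methoxy}-3-iodo-5-methoxyphenyl)propoxy]dimethylsilane | COc1cc(CCCO[Si](C)(C)C(C)(C)C)cc(I)c1OCc1ccc(OCc2ccccc2)c(OC)c1 | intermediate
10 | methyl 2-[2-{[4-(benzyloxy)-3-methoxyphenyl]methoxy}-5-{3-[(tert-butyldimethylsilyl)oxy]propyl}-3-methoxyphenyl]acetate | COC(=O)Cc1cc(CCCO[Si](C)(C)C(C)(C)C)cc(OC)c1OCc1ccc(OCc2ccccc2)c(OC)c1 | intermediate
11 | methyl 2-diazo-2-[2-{[4-(benzyloxy)-3-methoxyphenyl]methoxy}-5-{3-[(tert-butyldimethylsilyl)oxy]propyl}-3-methoxyphenyl]acetate | COC(=O)C(=[N+]=[N-])c1cc(CCCO[Si](C)(C)C(C)(C)C)cc(OC)c1OCc1ccc(OCc2ccccc2)c(OC)c1 | intermediate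
12 | methyl (2S,3R)-2-[4-(benzyloxy)-3-methoxyphenyl]-5-{3-[(tert-butyldimethylsilyl)oxy]propyl}-7-methoxy-2,3-dihydro-1-benzofuran-3-carboxylate (cis) | COc1cc([C@H]2Oc3c(OC)cc(CCCO[Si](C)(C)C(C)(C)C)cc3[C@H]2C(=O)OC)ccc1OCc1ccccc1 | intermediate
13 | methyl (2S,3S)-2-[4-(benzyloxy)-3-methoxyphenyl]-5-{3-[(tert-butyldimethylsilyl)oxy]propyl}-7-methoxy-2,3-dihydro-1-benzofuran-3-carboxylate (trans) | COc1cc([C@H]2Oc3c(OC)cc(CCCO[Si](C)(C)C(C)(C)C)cc3[C@@H]2C(=O)OC)ccc1OCc1ccccc1 | intermediate
14 | [(2S,3R)-2-[4-(benzyloxy)-3-methoxyphenyl]-5-{3-[(tert-butyldimethylsilyl)oxy]propyl}-7-methoxy-2,3-dihydro-1-benzofuran-3-yl]methanol | COc1cc([C@H]2Oc3c(OC)cc(CCCO[Si](C)(C)C(C)(C)C)cc3[C@@H]2CO)ccc1OCc1ccccc1 | intermediate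
15 | tert-butyl{3-[(2S,3R)-2-[4-(benzyloxy)-3-methoxyphenyl]-3-[(benzyloxy)methyl]-7-methoxy-2,3-dihydro-1-benzofuran-5-yl]propoxy}dimethylsilane | COc1cc([C@H]2Oc3c(OC)cc(CCCO[Si](C)(C)C(C)(C)C)cc3[C@@H]2COCc2ccccc2)ccc1OCc1ccccc1 | intermediate
16 | 3-[(2S,3R)-2-[4-(benzyloxy)-3-methoxyphenyl]-3-[(benzyloxy)methyl]-7-methoxy-2,3-dihydro-1-benzofuran-5-yl]propan-1-ol | COc1cc([C@H]2Oc3c(OC)cc(CCCO)cc3[C@@H]2COCc2ccccc2)ccc1OCc1ccccc1 | intermediate
17 | pyridinium 3-[(2S,3R)-2-[4-(benzyloxy)-3-methoxyphenyl]-3-[(benzyloxy)methyl]-7-methoxy-2,3-dihydro-1-benzofuran-5-yl]propyl sulfate | COc1cc([C@H]2Oc3c(OC)cc(CCCOS(=O)(=O)[O-])cc3[C@@H]2COCc2ccccc2)ccc1OCc1ccccc1.c1cc[nH+]cc1 | intermediate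
18 | sodium 3-[(2S,3R)-2-[4-(benzyloxy)-3-methoxyphenyl]-3-[(benzyloxy)methyl]-7-methoxy-2,3-dihydro-1-benzofuran-5-yl]propyl sulfate | COc1cc([C@H]2Oc3c(OC)cc(CCCOS(=O)(=O)[O-])cc3[C@@H]2COCc2ccccc2)ccc1OCc1ccccc1.[Na+] | intermediate
19 | sodium 3-[(2S,3R)-2-(4-hydroxy-3-methoxyphenyl)-3-(hydroxymethyl)-7-methoxy-2,3-dihydro-1-benzofuran-5-yl]propyl sulfate | COc1cc([C@H]2Oc3c(OC)cc(CCCOS(=O)(=O)[O-])cc3[C@@H]2CO)ccc1O.[Na+] | intermediate
20 | 3-[(2S,3R)-2-(4-hydroxy-3-methoxyphenyl)-3-(hydroxymethyl)-7-methoxy-2,3-dihydro-1-benzofuran-5-yl]propyl hydrogen sulfate | COc1cc([C@H]2Oc3c(OC)cc(CCCOS(=O)(=O)O)cc3[C@@H]2CO)ccc1O | target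

**Step count**

Total: 15 steps. Longest linear sequence: 13 steps (1, 2, 5–15 from eugenol; equally 3, 4, 5–15 from O-benzylvanillin).

**Steps most likely to fail**

1. Step 9. The strongly donating 4-benzyloxy-3-methoxyphenyl group may turn the insertion into a stepwise hydride transfer, so that the benzylic cation and the rhodium enolate recombine outside the ligand pocket and enantiocontrol at C2 erodes. The carbene may also attack the electron-rich arene. Fallback (resolution instead of asymmetric catalysis): from 11, Rh2(OAc)4 (1 mol %) in CH2Cl2 at rt should close ring B without enantiocontrol to the racemic cis ester F1. NaOMe in MeOH should then equilibrate it to the racemic trans ester F2. Preparative chromatography on a cellulose tris(3,5-dimethylphenylcarbamate) phase would separate the enantiomers, and the (2S,3S) enantiomer is 13, where the route is rejoined.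

2. Step 7. Transmetalation and reductive elimination next to the bulky ortho benzyloxy group may be slow, so that protodeiodination of the aryl iodide or a second arylation of the product enolate takes over. Fallback (aryl nucleophile instead of enolate nucleophile): from 9, iodine–magnesium exchange with iPrMgCl·LiCl in THF at −20 °C should give the arylmagnesium chloride F3. Acylation with excess dimethyl oxalate at −78 °C would give the methyl arylglyoxylate F4. Condensation with tosylhydrazide in MeOH at 50 °C gives the tosylhydrazone F5, and DBU in CH2Cl2 should expel toluenesulfinate (Bamford–Stevens-type) to give the diazo ester directly. The route is rejoined at 11 and step 8 is no longer needed.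

3. Step 15. The primary alkyl benzyl ether is cleaved more slowly than the aryl benzyl ether, and prolonged exposure may open the benzylic C2–O1 bond of ring B by over-reduction. Once the free sulfuric monoester is liberated, acid-promoted ionisation at C2 may also set in. Fallback (final unmasking by transesterification instead of hydrogenolysis): from 14, a short hydrogenolysis (H2, Pd/C, EtOAc, rt) that has to remove only the fast-reacting aryl benzyl ether should give the phenol F6. Ac2O, pyridine and 4-(dimethylamino)pyridine give the diacetate F7, and HF·pyridine in THF frees the side-chain alcohol F8. SO3·pyridine gives the pyridinium sulfate F9, and aq. NaHCO3 the sodium sulfate F10. Zemplén methanolysis (NaOMe, MeOH, then adjustment to pH 7) removes both acetates and returns to the route at 19, which is acidified and desalted as in step 15.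

**Further compounds**

F1 | step 9 | racemic cis ester (1:1 mixture of 12 and its enantiomer) | COc1cc([C@H]2Oc3c(OC)cc(CCCO[Si](C)(C)C(C)(C)C)cc3[C@H]2C(=O)OC)ccc1OCc1ccccc1.COc1cc([C@@H]2Oc3c(OC)cc(CCCO[Si](C)(C)C(C)(C)C)cc3[C@@H]2C(=O)OC)ccc1OCc1ccccc1
F2 | step 9 | racemic trans ester (1:1 mixture of 13 and its enantiomer) | COc1cc([C@H]2Oc3c(OC)cc(CCCO[Si](C)(C)C(C)(C)C)cc3[C@@H]2C(=O)OC)ccc1OCc1ccccc1.COc1cc([C@@H]2Oc3c(OC)cc(CCCO[Si](C)(C)C(C)(C)C)cc3[C@H]2C(=O)OC)ccc1OCc1ccccc1
F3 | step 7 | [2-{[4-(benzyloxy)-3-methoxyphenyl]methoxy}-5-{3-[(tert-butyldimethylsilyl)oxy]propyl}-3-methoxyphenyl]magnesium chloride | COc1cc(CCCO[Si](C)(C)C(C)(C)C)cc([Mg]Cl)c1OCc1ccc(OCc2ccccc2)c(OC)c1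
F4 | step 7 | methyl 2-[2-{[4-(benzyloxy)-3-methoxyphenyl]methoxy}-5-{3-[(tert-butyldimethylsilyl)oxy]propyl}-3-methoxyphenyl]-2-oxoacetate | COC(=O)C(=O)c1cc(CCCO[Si](C)(C)C(C)(C)C)cc(OC)c1OCc1ccc(OCc2ccccc2)c(OC)c1
F5 | step 7 | tosylhydrazone of F4, methyl 2-[2-{[4-(benzyloxy)-3-methoxyphenyl]methoxy}-5-{3-[(tert-butyldimethylsilyl)oxy]propyl}-3-methoxyphenyl]-2-[2-(4-methylbenzenesulfonyl)hydrazinylidene]acetate | COC(=O)C(=NNS(=O)(=O)c1ccc(C)cc1)c1cc(CCCO[Si](C)(C)C(C)(C)C)cc(OC)c1OCc1ccc(OCc2ccccc2)c(OC)c1
F6 | step 15 | 4-[(2S,3R)-5-{3-[(tert-butyldimethylsilyl)oxy]propyl}-3-(hydroxymethyl)-7-methoxy-2,3-dihydro-1-benzofuran-2-yl]-2-methoxyphenol | COc1cc([C@H]2Oc3c(OC)cc(CCCO[Si](C)(C)C(C)(C)C)cc3[C@@H]2CO)ccc1O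
F7 | step 15 | diacetate of F6, [(2S,3R)-2-(4-acetoxy-3-methoxyphenyl)-5-{3-[(tert-butyldimethylsilyl)oxy]propyl}-7-methoxy-2,3-dihydro-1-benzofuran-3-yl]methyl acetate | COc1cc([C@H]2Oc3c(OC)cc(CCCO[Si](C)(C)C(C)(C)C)cc3[C@@H]2COC(C)=O)ccc1OC(C)=O
F8 | step 15 | [(2S,3R)-2-(4-acetoxy-3-methoxyphenyl)-5-(3-hydroxypropyl)-7-methoxy-2,3-dihydro-1-benzofuran-3-yl]methyl acetate | COc1cc([C@H]2Oc3c(OC)cc(CCCO)cc3[C@@H]2COC(C)=O)ccc1OC(C)=O
F9 | step 15 | pyridinium 3-[(2S,3R)-3-(acetoxymethyl)-2-(4-acetoxy-3-methoxyphenyl)-7-methoxy-2,3-dihydro-1-benzofuran-5-yl]propyl sulfate | COc1cc([C@H]2Oc3c(OC)cc(CCCOS(=O)(=O)[O-])cc3[C@@H]2COC(C)=O)ccc1OC(C)=O.c1cc[nH+]cc1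
F10 | step 15 | sodium 3-[(2S,3R)-3-(acetoxymethyl)-2-(4-acetoxy-3-methoxyphenyl)-7-methoxy-2,3-dihydro-1-benzofuran-5-yl]propyl sulfate | COc1cc([C@H]2Oc3c(OC)cc(CCCOS(=O)(=O)[O-])cc3[C@@H]2COC(C)=O)ccc1OC(C)=O.[Na+]
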